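**Tempting shortcut.** A doubled catalyst tempts one to run the clock twice as fast, but that shortcut needs every route to product to pass through catalyst. The south run, charged with product, makes more in its first 4.9 min than the north-east run does.

| setting | north-east | north-west | south-west | south | north |
|---|---|---|---|---|---|
| substrate | 0.120 M | 0.0720 M | 0.360 M | 0.120 M | 0.360 M |
| free catalyst | 0.0120 M | 0.0120 M | 0.0120 M | 0.0120 M | 0.0240 M |
| product |  |  |  | 0.0360 M |  |
| time |  |  |  |  | 65 min |

| run | time / min | [product] / M |
|---|---|---|
| north-east run | 4.9 | 0.0075 |
| north-east run | 15 | 0.0244 |
| north-east run | 29 | 0.0438 |
| north-east run | 45 | 0.0624 |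
| north-east run | 65 | 0.0792 |
| north-west run | 4.9 | 0.0052 |
| north-west run | 15 | 0.0140 |
| north-west run | 29 | 0.0248 |
| north-west run | 45 | 0.0362 |
| north-west run | 65 | 0.0457 |
| south-west run | 4.9 | 0.0258 |
| south-west run | 15 | 0.0829 |
| south-west run | 29 | 0.1582 |
| south-west run | 45 | 0.2270 |
| south-west run | 65 | 0.2840 |
| south run | 4.9 | 0.0456 |
| south run | 15 | 0.0646 |
| south run | 29 | 0.0856 |
| south run | 45 | 0.1030 |
| south run | 65 | 0.1193 |

(each reading ± 4 × 10⁻⁴ M)

- apparent order in [substrate] of the starting rate, round the charge of the north-east run (the rate where two percent of its substrate have turned into product) (one fixed amount of product, the same in the runs compared)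
- product in the north run at 65 min, as a share of the substrate charged

- Overall: substrate -> product, with free catalyst as catalyst.
- Constant volume, constant temperature.
- An order is taken over about fifteen percent of the charge, up and down.

**Two routes.** The rate per [substrate], the specific rate, reads 0.0152 min⁻¹ over the first span of the south-west run and 0.0185 min⁻¹ over the second, so it climbs with product. Read back to zero product, it is 0.0141 min⁻¹. That is the catalyst route, pseudo-first-order in substrate while the catalyst holds, and the climb is the product route. The climb equals that starting value at 0.176 M: call this the handover product, [P]×, the amount of product at which the product route matches the catalyst route at 0.0120 M of catalyst. With both routes taken to scale with [substrate] at fixed product, I reckon the order as 1.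

**Two extremes.** Suppose the catalyst route scales with catalyst, which no run tested. Then the north run has a specific rate of 0.0283 min⁻¹ at zero product, and its [P]× rises to 0.352 M, close to its 0.360 M charge. With the catalyst route alone and undiminished, simple first-order decay gives 84.1% in 65 min. With both routes undiminished, the logistic curve gives 95.2%. The product route should lift the flask above the first figure. It should stay below the second, since the last south-west span reads 0.0273 min⁻¹ against 0.0346 min⁻¹ on the line. I commit to about 89.6%.

**The forecast.** The forecast gives an order of 1 (0.85 to 1.15) and 97.5% (91% to 99.5%), on a reckoning that “assumes first order in catalyst, doubling effective time”. Its figure stands above my upper extreme.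

**The result.** The flask gives an order of 1.0 and 89.9%, which is 7.6 percentage points below the forecast.

    free catalyst + substrate → product + free catalyst (1.176 M⁻¹ min⁻¹)
    free catalyst + product → spent catalyst + product (0.1440 M⁻¹ min⁻¹)
    substrate + product → 2 product (0.09120 M⁻¹ min⁻¹)

**Handover used.** At 65 min the north run holds 0.324 M of product, below the [P]× of 0.352 M reckoned for its catalyst charge, yet the product route still counts: without the reaction of substrate with product, the north run falls from 89.9% to 66.7% at that time. For the south run, [P]× from the south-west readings puts the rate above the north-east run's by a factor of 1.20, and where two percent of the north-east charge has turned, the south run's rate stands to the north-east run's at a ratio of 1.22.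

The numbers in the tables were computed on assumed constants, noise included.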